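## Structural features

- The target is a monocyclic oxolane, numbered here O1, C2, C3, C4, C5. C2 carries a 3,4,5-trimethoxyphenyl ring, C3 a hydroxymethyl group, C4 a 2,4,5-trimethoxybenzyl group, and C5 is an unsubstituted OCH2.
- C2, C3 and C4 are contiguous stereocentres, all R. On the ring these descriptors place the aryl, hydroxymethyl and benzyl groups on one face (2,3-cis and 3,4-cis), so H–C2, H–C3 and H–C4 share the other face.
- This all-cis array is the contra-thermodynamic one, the C2 epimer of the usual 2,3-trans-3,4-cis lignan pattern. None of the three groups can therefore be placed by equilibration.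
- C2 is a benzylic ether carbon para to a methoxy group. Acid can ionise the C2–O1 bond and epimerise C2, and hydrogenolysis catalysts can cleave the same bond.
- The 2,4,5-trimethoxyphenyl ring is very electron-rich, so oxidants and strong electrophiles are avoided. The primary alcohol is the only group that needs protection.
- The real difficulty is to set three cis centres kinetically, in the absolute sense, with the aryl group on the crowded face, and then never expose C2 to acid.
- The key step exploits the C2–C3–C4 segment. C2 is a carbinol-type carbon, and C4 carries two one-carbon branches (C5 and the benzylic CH2), so the segment is the retron of a homoallylic alcohol with C4 as a 1,1-disubstituted alkene carbon. The 2,3-cis relation is the syn adduct of a closed allylboration, and the cis hydrogen at C4 can be added last, from the open face of the ring.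

## Logic of the disconnections

In one sentence: 8 is made by a catalytic enantioselective, chair-controlled allylboration of 6 with 5, which forms C2–C3, sets C2 and C3 syn, and leaves C4 as a methylidene carbon.

**15 ⇒ 14.** The O–Si bond of the primary alcohol is cut. A silyl ether is removable by fluoride without acid, which protects the C2 benzylic ether. The forward step must be non-acidic.

**14 ⇒ 11 + 12 (through 13).** The arene–CH2 bond of the C4 side chain and the C4–H bond are cut. This removes the C4 stereocentre and the whole second arene, leaving an exocyclic methylidene on a ring that already holds C2 and C3. The forward hydroboration must deliver hydrogen to C4 from the face opposite the cis C2 and C3 substituents, and the alkylborane must couple with an electron-rich aryl bromide.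

**11 ⇒ 9 (through 10).** The O1–C5 bond is cut. The ring opens to a 1,4-diol whose primary hydroxyl is allylic and whose secondary hydroxyl is the C2 carbinol. The forward step must activate only the primary hydroxyl, so that O1 stays on C2 and C2 keeps its configuration.

**9 ⇒ 8.** The C5 oxidation level is changed from alcohol to ester. The ester is what controls the alkene geometry of 5 further back. The forward step is a 1,2-reduction that must spare the silyl ether.

**8 ⇒ 5 + 6 (through 7), the key disconnection.** The C2–C3 bond is cut. Two stereocentres are traded for one alkene geometry and one catalyst, and the target falls into an achiral boronate and a commercial aldehyde. The forward step must transfer the alkene geometry faithfully (syn) and select the Re face of 6 without acid strong enough to ionise the benzylic carbinol.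

**5 ⇒ 4 ⇒ 3 ⇒ 1 + 2.** The C–B bond is cut with allylic transposition, then the acetate, then the C–C bond between the C3 carbon and its CH2OSi-bearing neighbour. This leads to two commercial compounds. The borylation must give the alkene with the CH2OSi group cis to CH2B.

## Other disconnections considered

**Alternative 1: (the first that comes to mind).**
- Cut: C2–C3 as a lactone aldol and O1–C2 as an etherification.
- Forward: the enolate of the β-benzyl-γ-butyrolactone A1 adds to 6, hydride reduction gives the triol A2, and the ring is closed between C2 and the hydroxymethyl group on C4.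
- Ground for rejection: the trans lactone gives 3,4-cis correctly, but the ring closure must choose between two primary hydroxyls. The easy closure, acid through the C2 benzylic cation, is under thermodynamic control and should give the 2,3-trans epimer. The kinetic closure needs a defined carbinol configuration, which a lactone-enolate aldol with an aryl aldehyde does not reliably supply. The hardest centre is left to the last step under the wrong kind of control.

**Alternative 2:**
- Cut: no C–C bond, only the ring C–H bonds at C2, C3 and C4.
- Forward: enantioselective all-cis hydrogenation of the flat furan A3, which is quickly available by a Feist–Benary condensation, followed by ester reduction.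
- Ground for rejection: this is the shortest plan on paper and the all-cis relation is inherent. However, no catalyst class is established for enantioface selection on a 2-aryl-3,4-disubstituted furan. The product's C2–O1 benzylic ether is also exposed to the same metal and hydrogen. The saving in steps would be lost to a resolution.

**Alternative 3:**
- Cut: C2–C3 and O1–C5 in one (3+2) cycloaddition.
- Forward: a palladium–trimethylenemethane dipole from the cyano-substituted donor A4 adds to 6 and gives the methylidene oxolane A5, which would share the endgame of the chosen route.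
- Ground for rejection: the C2/C3 relation arises from an open zwitterion (aldol-type addition, then ring closure) with no closed transition state, so 2,3-trans or a mixture is expected. The nitrile must then pass through an aldehyde that can epimerise at C3 toward trans. The chosen allylboration is the stereochemically defined, stepwise equivalent: two more steps, but 2,3-cis fixed by alkene geometry.

Key step: step 4

## Route

Remark: the (R)-configured phosphoric acid is assumed to favour Re-face addition, by analogy with allyl and crotyl pinacol boronates. If the ester-bearing boronate responds in the opposite sense, the (S)-acid is used and nothing else changes. Locants C2–C5 refer to the oxolane of the target.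

Step 1
Reactants: 1 (tert-butyldimethylsilyloxy)acetaldehyde; 2 methyl acrylate
Product: 3 methyl 4-[(tert-butyldimethylsilyl)oxy]-3-hydroxy-2-methylidenebutanoate (racemic)
Conditions: DABCO (0.5 equiv), methyl acrylate (3 equiv), MeOH (cat.), rt
Reagents that add atoms: none
Why: Morita–Baylis–Hillman reaction, for which α-oxygenated aldehydes are among the most reactive acceptors. The carbinol centre is made racemic on purpose, because it becomes an alkene carbon in step 3.

Step 2
Reactants: 3 methyl 4-[(tert-butyldimethylsilyl)oxy]-3-hydroxy-2-methylidenebutanoate
Product: 4 methyl 3-(acetyloxy)-4-[(tert-butyldimethylsilyl)oxy]-2-methylidenebutanoate (racemic)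
Conditions: Ac2O, pyridine, DMAP (cat.), CH2Cl2, 0 °C
Reagents that add atoms: acetic anhydride CC(=O)OC(C)=O
Why: Standard acylation of a secondary allylic alcohol. The low temperature suppresses allylic transposition of the acetate, which would in any case lead to the same allylpalladium intermediate in step 3.

Step 3
Reactants: 4 methyl 3-(acetyloxy)-4-[(tert-butyldimethylsilyl)oxy]-2-methylidenebutanoate
Product: 5 methyl (2E)-4-[(tert-butyldimethylsilyl)oxy]-2-[(4,4,5,5-tetramethyl-1,3,2-dioxaborolan-2-yl)methyl]but-2-enoate
Conditions: B2pin2, Pd2(dba)3 (2.5 mol%), toluene, 50 °C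
Reagents that add atoms: bis(pinacolato)diboron CC1(C)OB(OC1(C)C)B1OC(C)(C)C(C)(C)O1
Why: Miyaura-type allylic borylation: zerovalent palladium ionises the acetate, the acetate-activated diboron transmetalates, and boron goes to the unsubstituted allyl terminus. The trisubstituted alkene should form with CH2OTBS trans to the ester and cis to CH2B, the geometry favoured in substitutions of Morita–Baylis–Hillman acetates with transposition.

Step 4
Reactants: 5 methyl (2E)-4-[(tert-butyldimethylsilyl)oxy]-2-[(4,4,5,5-tetramethyl-1,3,2-dioxaborolan-2-yl)methyl]but-2-enoate; 6 3,4,5-trimethoxybenzaldehyde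
Product: 8 methyl (3R,4R)-3-({[tert-butyl(dimethyl)silyl]oxy}methyl)-4-hydroxy-2-methylidene-4-(3,4,5-trimethoxyphenyl)butanoate, via O-pinacolboryl ether 7 (not isolated)
Conditions: (R)-TRIP [(R)-3,3'-bis(2,4,6-triisopropylphenyl)-1,1'-binaphthyl-2,2'-diyl hydrogen phosphate] (10 mol%), 4 Å MS, toluene, 0 °C to rt; aq. NaHCO3
Reagents that add atoms: none
Why: The phosphoric acid hydrogen-bonds to one dioxaborolane oxygen of 5, which raises the Lewis acidity of boron, and through its phosphoryl oxygen to the formyl C–H of 6; the aldehyde oxygen then binds boron and the γ-carbon of 5 attacks the carbonyl carbon through a closed six-membered chair (Zimmerman–Traxler) transition state with allylic transposition, which forms the C2–C3 bond of the target and turns the former CH2B carbon into the methylidene group on C4. The closest known reaction types are the chiral phosphoric acid-catalysed allyl- and crotylboration of aryl aldehydes with pinacol boronates and the Brønsted or Lewis acid-accelerated additions of 2-alkoxycarbonyl allylboronates to aldehydes. No ring of the target is closed in this step (the oxolane follows in step 6 by 5-exo-tet displacement); the step delivers the whole C2–C5 chain with C5 as the ester. C3 is controlled by the alkene geometry of 5: the CH2OTBS group, cis to CH2B, is forced axial in the chair while the aryl group of 6 sits equatorial, which gives the syn (3R,4R) adduct, and syn maps onto 2,3-cis in the oxolane. C2 (C4 of 8) is controlled by the catalyst, the (R)-acid being expected to expose the Re face of the aldehyde as it does for allyl and crotyl pinacol boronates. The step needs enantioface selectivity and strict transfer of alkene geometry; the latter is secured by the configurational stability of the allyl pinacol boronate and the closed transition state, the former by the fact that the ester slows the uncatalysed addition so strongly (this reagent class is known to need heating to about 100 °C) that the acid-bound pathway should dominate even at ambient temperature. The acid is too weak to ionise the electron-rich benzylic carbinol of 7 or 8, and the buffered work-up avoids an acid-promoted lactonisation through a benzylic cation that would erode the syn relationship.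

Step 5
Reactants: 8 methyl (3R,4R)-3-({[tert-butyl(dimethyl)silyl]oxy}methyl)-4-hydroxy-2-methylidene-4-(3,4,5-trimethoxyphenyl)butanoate
Product: 9 (1R,2R)-2-({[tert-butyl(dimethyl)silyl]oxy}methyl)-3-methylidene-1-(3,4,5-trimethoxyphenyl)butane-1,4-diol
Conditions: i-Bu2AlH (3.5 equiv), CH2Cl2, −78 to −20 °C; aq. potassium sodium tartrate
Reagents that add atoms: none
Why: 1,2-Reduction of an acrylate ester to the allylic alcohol by an aluminium hydride, as is routine for Morita–Baylis–Hillman-type esters. The conditions are non-acidic, the silyl ether survives, and no stereocentre is touched.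

Step 6
Reactants: 9 (1R,2R)-2-({[tert-butyl(dimethyl)silyl]oxy}methyl)-3-methylidene-1-(3,4,5-trimethoxyphenyl)butane-1,4-diol
Product: 11 tert-butyl(dimethyl){[(2R,3R)-4-methylidene-2-(3,4,5-trimethoxyphenyl)oxolan-3-yl]methoxy}silane, via primary allylic tosylate 10 (not isolated)
Conditions: TsCl (1.05 equiv), Et3N, DMAP (cat.), CH2Cl2, −10 °C; then 40 °C
Reagents that add atoms: none
Why: Williamson-type cycloetherification: the unhindered primary allylic hydroxyl is sulfonylated in preference to the branched secondary benzylic one, and the benzylic hydroxyl then displaces the allylic sulfonate in a 5-exo-tet closure (direct and allylically transposed attack give the same product). The C2–O bond is never broken, so C2 keeps its configuration and the syn relation of 9 becomes 2,3-cis.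

Step 7
Reactants: 11 tert-butyl(dimethyl){[(2R,3R)-4-methylidene-2-(3,4,5-trimethoxyphenyl)oxolan-3-yl]methoxy}silane; 12 1-bromo-2,4,5-trimethoxybenzene
Product: 14 tert-butyl(dimethyl){[(2R,3R,4R)-2-(3,4,5-trimethoxyphenyl)-4-[(2,4,5-trimethoxyphenyl)methyl]oxolan-3-yl]methoxy}silane, via B-alkyl-9-BBN adduct 13 (not isolated)
Conditions: 9-BBN, THF, 0 °C to rt; then 12, Pd(OAc)2 (5 mol%), SPhos (10 mol%), aq. K3PO4, THF, 65 °C
Reagents that add atoms: none
Why: Hydroboration followed by B-alkyl Suzuki–Miyaura coupling. 9-BBN places boron on the exocyclic carbon and hydrogen on C4 from the ring face opposite the cis C2-aryl and C3-CH2OTBS groups, so the new CH2 branch ends up cis to both and C4 is set as R. The coupling acts at the primary carbon and leaves the stereocentres alone.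

Step 8
Reactants: 14 tert-butyl(dimethyl){[(2R,3R,4R)-2-(3,4,5-trimethoxyphenyl)-4-[(2,4,5-trimethoxyphenyl)methyl]oxolan-3-yl]methoxy}silane
Product: 15 [(2R,3R,4R)-2-(3,4,5-trimethoxyphenyl)-4-[(2,4,5-trimethoxyphenyl)methyl]oxolan-3-yl]methanol
Conditions: Bu4NF, THF, 0 °C to rt
Reagents that add atoms: none
Why: Fluoride cleavage of a primary silyl ether. No acid is used, so the benzylic C2–O1 bond and the all-cis array are not at risk.

## Compound list

1 | (tert-butyldimethylsilyloxy)acetaldehyde | O=CCO[Si](C)(C)C(C)(C)C | starting material
2 | methyl acrylate | C=CC(=O)OC | starting material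
3 | methyl 4-[(tert-butyldimethylsilyl)oxy]-3-hydroxy-2-methylidenebutanoate (racemic) | C=C(C(=O)OC)C(O)CO[Si](C)(C)C(C)(C)C | intermediate
4 | methyl 3-(acetyloxy)-4-[(tert-butyldimethylsilyl)oxy]-2-methylidenebutanoate (racemic) | C=C(C(=O)OC)C(OC(C)=O)CO[Si](C)(C)C(C)(C)C | intermediate
5 | methyl (2E)-4-[(tert-butyldimethylsilyl)oxy]-2-[(4,4,5,5-tetramethyl-1,3,2-dioxaborolan-2-yl)methyl]but-2-enoate | COC(=O)/C(CB1OC(C)(C)C(C)(C)O1)=C/CO[Si](C)(C)C(C)(C)C | intermediate
6 | 3,4,5-trimethoxybenzaldehyde | COc1cc(C=O)cc(OC)c1OC | starting material
7 | methyl (3R,4R)-3-({[tert-butyl(dimethyl)silyl]oxy}methyl)-2-methylidene-4-[(4,4,5,5-tetramethyl-1,3,2-dioxaborolan-2-yl)oxy]-4-(3,4,5-trimethoxyphenyl)butanoate (formed in the flask) | C=C(C(=O)OC)[C@H](CO[Si](C)(C)C(C)(C)C)[C@@H](OB1OC(C)(C)C(C)(C)O1)c1cc(OC)c(OC)c(OC)c1 | intermediate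
8 | methyl (3R,4R)-3-({[tert-butyl(dimethyl)silyl]oxy}methyl)-4-hydroxy-2-methylidene-4-(3,4,5-trimethoxyphenyl)butanoate | C=C(C(=O)OC)[C@H](CO[Si](C)(C)C(C)(C)C)[C@@H](O)c1cc(OC)c(OC)c(OC)c1 | intermediate
9 | (1R,2R)-2-({[tert-butyl(dimethyl)silyl]oxy}methyl)-3-methylidene-1-(3,4,5-trimethoxyphenyl)butane-1,4-diol | C=C(CO)[C@H](CO[Si](C)(C)C(C)(C)C)[C@@H](O)c1cc(OC)c(OC)c(OC)c1 | intermediate
10 | (3R,4R)-3-({[tert-butyl(dimethyl)silyl]oxy}methyl)-4-hydroxy-2-methylidene-4-(3,4,5-trimethoxyphenyl)butyl 4-methylbenzenesulfonate (formed in the flask) | Cc1ccc(cc1)S(=O)(=O)OCC(=C)[C@H](CO[Si](C)(C)C(C)(C)C)[C@@H](O)c1cc(OC)c(OC)c(OC)c1 | intermediate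
11 | tert-butyl(dimethyl){[(2R,3R)-4-methylidene-2-(3,4,5-trimethoxyphenyl)oxolan-3-yl]methoxy}silane | C=C1CO[C@@H](c2cc(OC)c(OC)c(OC)c2)[C@H]1CO[Si](C)(C)C(C)(C)C | intermediate
12 | 1-bromo-2,4,5-trimethoxybenzene | COc1cc(OC)c(OC)cc1Br | starting material
13 | 9-{[(3R,4R,5R)-4-({[tert-butyl(dimethyl)silyl]oxy}methyl)-5-(3,4,5-trimethoxyphenyl)oxolan-3-yl]methyl}-9-borabicyclo[3.3.1]nonane (formed in the flask) | C1CC2CCCC(C1)B2C[C@H]1CO[C@@H](c2cc(OC)c(OC)c(OC)c2)[C@H]1CO[Si](C)(C)C(C)(C)C | intermediate
14 | tert-butyl(dimethyl){[(2R,3R,4R)-2-(3,4,5-trimethoxyphenyl)-4-[(2,4,5-trimethoxyphenyl)methyl]oxolan-3-yl]methoxy}silane | COc1cc(OC)c(OC)cc1C[C@H]1CO[C@@H](c2cc(OC)c(OC)c(OC)c2)[C@H]1CO[Si](C)(C)C(C)(C)C | intermediate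
15 | [(2R,3R,4R)-2-(3,4,5-trimethoxyphenyl)-4-[(2,4,5-trimethoxyphenyl)methyl]oxolan-3-yl]methanol | COc1cc(OC)c(OC)cc1C[C@H]1CO[C@@H](c2cc(OC)c(OC)c(OC)c2)[C@H]1CO | target

## Step count and least certain steps

Total step count: 8. Longest linear sequence: 8 steps (1 to 15); 6 and 12 enter as commercial compounds.

**Step 4 (key step).**
- What may go wrong: slow turnover. The boronate is deactivated by its ester and must place a substituent axial in the chair, and a weak Brønsted acid may not accelerate it enough. Raising the temperature would then erode enantioface discrimination. A second risk is acid-promoted ionisation at the electron-rich benzylic carbinol, which would cost the syn relation.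
- Fallback (sets out from 3 and 6, returns at 8): 3 is converted with N-bromosuccinimide and dimethyl sulfide (CH2Cl2, 0 °C), with allylic transposition, into methyl (2Z)-2-(bromomethyl)-4-[(tert-butyldimethylsilyl)oxy]but-2-enoate F1. A catalytic asymmetric Nozaki–Hiyama–Kishi allylation of 6 with F1 follows (CrCl2 (10 mol%), a chiral carbazole-bis(oxazoline) ligand, Mn powder, Me3SiCl, THF, rt; aqueous citric acid work-up). The allylchromium species should settle into the geometry with the γ-substituent trans to the ester and add through a chair, giving the syn adduct 8. The ligand enantiomer is chosen for the 4R carbinol.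

**Step 7.**
- What may go wrong: incomplete facial selectivity in the hydroboration, because boron sits on the exocyclic carbon, away from the ring substituents. Also slow oxidative addition of the electron-rich, ortho-substituted aryl bromide and slow transmetalation of the β-branched alkylborane, which would allow protodeboronation.
- Fallback (sets out from 11, returns at 14): the same hydroboration with oxidative work-up (NaBO3·4H2O) gives {(3S,4R,5R)-4-({[tert-butyl(dimethyl)silyl]oxy}methyl)-5-(3,4,5-trimethoxyphenyl)oxolan-3-yl}methanol F2, at which stage any C4 epimer can be removed. PPh3, imidazole and iodine give tert-butyl{[(2R,3R,4R)-4-(iodomethyl)-2-(3,4,5-trimethoxyphenyl)oxolan-3-yl]methoxy}dimethylsilane F3. The polarity of the coupling is then reversed: F3 reacts under Li2CuCl4 catalysis (THF, −20 °C) with (2,4,5-trimethoxyphenyl)magnesium bromide F4, made from 12 and Mg turnings, to give 14.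

**Step 6.**
- What may go wrong: sulfonylation at the benzylic hydroxyl, quaternisation of the amine by the reactive allylic sulfonate, participation of the silyl ether oxygen, or a base-induced silyl shift from the primary to the secondary oxygen. The last would let the wrong oxygen close a five-membered ring.
- Fallback (sets out from 9, returns at 11): selective acetylation of the primary allylic hydroxyl (AcCl, 2,4,6-collidine, CH2Cl2, −78 °C) gives (3R,4R)-3-({[tert-butyl(dimethyl)silyl]oxy}methyl)-4-hydroxy-2-methylidene-4-(3,4,5-trimethoxyphenyl)butyl acetate F5. Pd(PPh3)4 (5 mol%, THF, rt) then closes the ring by a Tsuji–Trost etherification through a 2-substituted allylpalladium intermediate. This runs under neutral conditions with no alkoxide and no sulfonate.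

**Step 3.**
- What may go wrong: loss of the allylpalladium intermediate by elimination toward a diene, allyl–allyl coupling between product and intermediate, or incomplete control of alkene geometry.
- Fallback (sets out from 3, returns at 5): Boc2O and DMAP (cat.) give methyl 3-[(tert-butoxycarbonyl)oxy]-4-[(tert-butyldimethylsilyl)oxy]-2-methylidenebutanoate F6. Copper-catalysed γ-selective borylation (CuCl (5 mol%), Xantphos, KOt-Bu (cat.), B2pin2, THF, 0 °C) then proceeds by borylcupration of the acrylate and β-elimination of the carbonate. No allylmetal is ionised, and the elimination should favour the alkene with CH2OTBS trans to the ester, giving 5.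

## Further compounds

F1 | step 4 | methyl (2Z)-2-(bromomethyl)-4-[(tert-butyldimethylsilyl)oxy]but-2-enoate | COC(=O)/C(CBr)=C/CO[Si](C)(C)C(C)(C)C
F2 | step 7 | {(3S,4R,5R)-4-({[tert-butyl(dimethyl)silyl]oxy}methyl)-5-(3,4,5-trimethoxyphenyl)oxolan-3-yl}methanol | OC[C@H]1CO[C@@H](c2cc(OC)c(OC)c(OC)c2)[C@H]1CO[Si](C)(C)C(C)(C)C
F3 | step 7 | tert-butyl{[(2R,3R,4R)-4-(iodomethyl)-2-(3,4,5-trimethoxyphenyl)oxolan-3-yl]methoxy}dimethylsilane | IC[C@H]1CO[C@@H](c2cc(OC)c(OC)c(OC)c2)[C@H]1CO[Si](C)(C)C(C)(C)C
F4 | step 7 | (2,4,5-trimethoxyphenyl)magnesium bromide | COc1cc(OC)c(OC)cc1[Mg]Br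
F5 | step 6 | (3R,4R)-3-({[tert-butyl(dimethyl)silyl]oxy}methyl)-4-hydroxy-2-methylidene-4-(3,4,5-trimethoxyphenyl)butyl acetate | CC(=O)OCC(=C)[C@H](CO[Si](C)(C)C(C)(C)C)[C@@H](O)c1cc(OC)c(OC)c(OC)c1
F6 | step 3 | methyl 3-[(tert-butoxycarbonyl)oxy]-4-[(tert-butyldimethylsilyl)oxy]-2-methylidenebutanoate (racemic) | C=C(C(=O)OC)C(OC(=O)OC(C)(C)C)CO[Si](C)(C)C(C)(C)C
A1 | alternative 1 | (4R)-4-[(2,4,5-trimethoxyphenyl)methyl]oxolan-2-one | COc1cc(OC)c(OC)cc1C[C@H]1COC(=O)C1
A2 | alternative 1 | (2R,3R)-2-[hydroxy(3,4,5-trimethoxyphenyl)methyl]-3-[(2,4,5-trimethoxyphenyl)methyl]butane-1,4-diol (carbinol centre not controlled) | COc1cc(OC)c(OC)cc1C[C@@H](CO)[C@H](CO)C(O)c1cc(OC)c(OC)c(OC)c1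
A3 | alternative 2 | methyl 2-(3,4,5-trimethoxyphenyl)-4-[(2,4,5-trimethoxyphenyl)methyl]furan-3-carboxylate | COC(=O)c1c(Cc2cc(OC)c(OC)cc2OC)coc1-c1cc(OC)c(OC)c(OC)c1
A4 | alternative 3 | 1-cyano-2-[(trimethylsilyl)methyl]prop-2-en-1-yl acetate | CC(=O)OC(C#N)C(=C)C[Si](C)(C)C
A5 | alternative 3 | (2R,3R)-4-methylidene-2-(3,4,5-trimethoxyphenyl)oxolane-3-carbonitrile | C=C1CO[C@@H](c2cc(OC)c(OC)c(OC)c2)[C@H]1C#N
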